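**Retrosynthetic overview**
- Target ⇐ global hydrogenolysis of its tetra-O-benzyl ether; the 4'-OMe is never protected or touched.
- Pyranone C ring ⇐ I2/DMSO oxidative cyclisation of a 2'-hydroxychalcone ⇐ Claisen–Schmidt condensation of a 3-benzylated phloroacetophenone dibenzyl ether with O-benzylisovanillin. The only free phenol sits next to the benzyl group, so closure can only give the 8-benzyl flavone.
- ArCH2–Ar' bond ⇐ proposed boron-templated deaminative aryl transfer from 4-(benzyloxy)phenylboronic acid to an ortho-Mannich base, via an o-quinone methide.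
- Mannich base ⇐ ortho-aminomethylation of 4,6-di-O-benzylphloroacetophenone ⇐ phloroacetophenone.
- Ring order: ring A, ring B and the benzyl ring are bought as arenes; the only ring built is the pyranone C ring (step 5).

Assumption: the target SMILES has no stereocentre and no stereogenic double bond, so the compound is achiral and "single enantiomer" simply means the structure as drawn.

**Step 1**
Reactants: 1 2',4',6'-trihydroxyacetophenone
Product: 2 1-[4,6-bis(benzyloxy)-2-hydroxyphenyl]ethan-1-one
Conditions: BnBr (2.05 equiv), K2CO3 (2.2 equiv), DMF, rt, 16 h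
Reagents that add atoms: benzyl bromide, BrCc1ccccc1
Why: Williamson etherification stops at the 4,6-dibenzyl ether because the remaining ortho hydroxyl is locked in a strong hydrogen bond to the acetyl C=O and is much less nucleophilic; no stereocentre is formed.

**Step 2**
Reactants: 2 1-[4,6-bis(benzyloxy)-2-hydroxyphenyl]ethan-1-one
Product: 3 1-{4,6-bis(benzyloxy)-3-[(dimethylamino)methyl]-2-hydroxyphenyl}ethan-1-one
Conditions: 37% aq. HCHO (1.2 equiv), 40% aq. Me2NH (1.2 equiv), EtOH, 50 °C, 12 h
Reagents that add atoms: formaldehyde, C=O; dimethylamine, CNC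
Why: Phenolic Mannich (ortho-aminomethylation) reaction in which the iminium is delivered to C3, the only free position ortho to the free OH, while C5 is flanked by two benzyloxy groups; no stereocentre is formed.

**Step 3**
Reactants: 3 1-{4,6-bis(benzyloxy)-3-[(dimethylamino)methyl]-2-hydroxyphenyl}ethan-1-one; 4 [4-(benzyloxy)phenyl]boronic acid
Product: 6 1-{4,6-bis(benzyloxy)-3-[4-(benzyloxy)benzyl]-2-hydroxyphenyl}ethan-1-one, via o-quinone methide 2-acetyl-3,5-bis(benzyloxy)-6-methylidenecyclohexa-2,4-dien-1-one 5 (not isolated)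
Conditions: 4 (1.5 equiv), 1,4-dioxane, 90 °C, 12 h; aq. NH4Cl work-up
Reagents that add atoms: none
Why: Proposed new method: boron-templated deaminative aryl transfer, in which the boronic acid condenses on the phenolic OH of 3 and is chelated by the neighbouring NMe2 (N→B), making the amine a leaving group; C–N ionisation then gives o-quinone methide 5 held on oxygen as a tetracoordinate boron "ate" complex, which passes its electron-rich aryl group to the exocyclic CH2 through a six-membered transition state, so the new CH2–aryl bond forms only ortho to that oxygen and only at the ipso carbon of the boronic acid; the closest known reaction types are the Petasis borono-Mannich reaction of salicylaldehydes, boronate 1,4-additions to o-quinone methides and thermal o-quinone methide release from phenolic Mannich bases, here proposed for the first time as a metal-free Mannich-base-to-diarylmethane arylation on a chelated 2-acylphenol; no stereocentre is formed.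

**Step 4**
Reactants: 6 1-{4,6-bis(benzyloxy)-3-[4-(benzyloxy)benzyl]-2-hydroxyphenyl}ethan-1-one; 7 3-(benzyloxy)-4-methoxybenzaldehyde
Product: 8 (E)-1-{4,6-bis(benzyloxy)-3-[4-(benzyloxy)benzyl]-2-hydroxyphenyl}-3-[3-(benzyloxy)-4-methoxyphenyl]prop-2-en-1-one
Conditions: KOH (50% aq., 5 equiv, regenerated base), EtOH–THF, rt, 36 h; then 1 M HCl
Reagents that add atoms: none
Why: Claisen–Schmidt aldol condensation of the methyl ketone enolate with a non-enolisable aldehyde gives the conjugated E-chalcone under thermodynamic control; the alkene geometry is lost on aromatisation in the next step.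

**Step 5**
Reactants: 8 (E)-1-{4,6-bis(benzyloxy)-3-[4-(benzyloxy)benzyl]-2-hydroxyphenyl}-3-[3-(benzyloxy)-4-methoxyphenyl]prop-2-en-1-one
Product: 10 5,7-bis(benzyloxy)-8-[4-(benzyloxy)benzyl]-2-[3-(benzyloxy)-4-methoxyphenyl]-4H-chromen-4-one, via racemic flavanone 5,7-bis(benzyloxy)-8-[4-(benzyloxy)benzyl]-2-[3-(benzyloxy)-4-methoxyphenyl]-2,3-dihydro-4H-chromen-4-one 9 (not isolated)
Conditions: I2 (10 mol %), DMSO, 120 °C, 3 h
Reagents that add atoms: none
Why: Oxidative cyclisation of a 2'-hydroxychalcone, in which the single free phenol (next to the benzyl group) closes by oxa-Michael addition to flavanone 9 and iodine-catalysed dehydrogenation with DMSO as terminal oxidant gives the flavone, so the benzyl group necessarily ends up at C8 and the transient C2 stereocentre is erased.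

**Step 6**
Reactants: 10 5,7-bis(benzyloxy)-8-[4-(benzyloxy)benzyl]-2-[3-(benzyloxy)-4-methoxyphenyl]-4H-chromen-4-one
Product: 11 5,7-dihydroxy-8-(4-hydroxybenzyl)-2-(3-hydroxy-4-methoxyphenyl)-4H-chromen-4-one
Conditions: H2 (1 atm), 10% Pd/C, THF–MeOH (1:1), rt, 6 h
Reagents that add atoms: none
Why: Catalytic hydrogenolysis cleaves the four aryl benzyl ethers, while the aryl methyl ether, the vinylogous-ester C2=C3 bond of the flavone and the diarylmethane C–C bonds are inert at 1 atm and room temperature; the target has no stereocentre.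

**Compound list**
1 | 2',4',6'-trihydroxyacetophenone | CC(=O)c1c(O)cc(O)cc1O | starting material
2 | 1-[4,6-bis(benzyloxy)-2-hydroxyphenyl]ethan-1-one | CC(=O)c1c(O)cc(OCc2ccccc2)cc1OCc3ccccc3 | intermediate
3 | 1-{4,6-bis(benzyloxy)-3-[(dimethylamino)methyl]-2-hydroxyphenyl}ethan-1-one | CC(=O)c1c(O)c(CN(C)C)c(OCc2ccccc2)cc1OCc3ccccc3 | intermediate
4 | [4-(benzyloxy)phenyl]boronic acid | OB(O)c1ccc(OCc2ccccc2)cc1 | starting material
5 | 2-acetyl-3,5-bis(benzyloxy)-6-methylidenecyclohexa-2,4-dien-1-one (o-quinone methide, boron-bound in the flask) | CC(=O)C1=C(OCc2ccccc2)C=C(OCc3ccccc3)C(=C)C1=O | intermediate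
6 | 1-{4,6-bis(benzyloxy)-3-[4-(benzyloxy)benzyl]-2-hydroxyphenyl}ethan-1-one | CC(=O)c1c(O)c(Cc2ccc(OCc3ccccc3)cc2)c(OCc4ccccc4)cc1OCc5ccccc5 | intermediate
7 | 3-(benzyloxy)-4-methoxybenzaldehyde | COc1ccc(C=O)cc1OCc2ccccc2 | starting material
8 | (E)-1-{4,6-bis(benzyloxy)-3-[4-(benzyloxy)benzyl]-2-hydroxyphenyl}-3-[3-(benzyloxy)-4-methoxyphenyl]prop-2-en-1-one | COc1ccc(/C=C/C(=O)c2c(O)c(Cc3ccc(OCc4ccccc4)cc3)c(OCc5ccccc5)cc2OCc6ccccc6)cc1OCc7ccccc7 | intermediate
9 | racemic 5,7-bis(benzyloxy)-8-[4-(benzyloxy)benzyl]-2-[3-(benzyloxy)-4-methoxyphenyl]-2,3-dihydro-4H-chromen-4-one | COc1ccc(C2CC(=O)c3c(OCc4ccccc4)cc(OCc5ccccc5)c(Cc6ccc(OCc7ccccc7)cc6)c3O2)cc1OCc8ccccc8 | intermediate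
10 | 5,7-bis(benzyloxy)-8-[4-(benzyloxy)benzyl]-2-[3-(benzyloxy)-4-methoxyphenyl]-4H-chromen-4-one | COc1ccc(-c2cc(=O)c3c(OCc4ccccc4)cc(OCc5ccccc5)c(Cc6ccc(OCc7ccccc7)cc6)c3o2)cc1OCc8ccccc8 | intermediate
11 | 5,7-dihydroxy-8-(4-hydroxybenzyl)-2-(3-hydroxy-4-methoxyphenyl)-4H-chromen-4-one | COc1ccc(-c2cc(=O)c3c(O)cc(O)c(Cc4ccc(O)cc4)c3o2)cc1O | target

**Totals**
Total step count: 6. Longest linear sequence: 6 steps (1 → 11).

**Three steps most likely to fail**

Step 3 (the proposed new step). The boron chelate may fail to ionise, the boronic acid may protodeboronate, or the o-quinone methide may oligomerise. The fallback uses known chemistry, sets out from compound 2 and comes back at compound 6. Compound 2 is iodinated ortho to the free OH with N-iodosuccinimide and catalytic TsOH in MeCN at 0 °C to give 1-[4,6-bis(benzyloxy)-2-hydroxy-3-iodophenyl]ethan-1-one F2. Commercial 4-(benzyloxy)benzyl chloride (ClCc1ccc(OCc2ccccc2)cc1) is converted with zinc dust and LiCl in THF into [4-(benzyloxy)benzyl]zinc chloride F3. Negishi coupling of the two (Pd(OAc)2/SPhos, THF, rt; 2.5 equiv of the zinc reagent added slowly because of the free phenol) gives 6.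

Step 2. The aminomethylation could go to C5, occur twice, or take place at the acetyl CH3. The fallback sets out from compound 2 and comes back at compound 3. Magnesium-phenoxide-directed ortho-formylation (MgCl2, Et3N, paraformaldehyde, MeCN, reflux), which is specific for the position ortho to the OH, gives 3-acetyl-4,6-bis(benzyloxy)-2-hydroxybenzaldehyde F1. Reductive amination with Me2NH and NaBH(OAc)3 in 1,2-dichloroethane at rt then gives 3.

Step 5. Hot I2/DMSO could oxidise the doubly benzylic ArCH2Ar group or iodinate ring A. Loss of the 5-O-benzyl group would be harmless, since all benzyl groups fall in step 6. The fallback sets out from compound 6 and comes back at compound 10 by a Baker–Venkataraman sequence. Steglich esterification of 6 with commercial 3-(benzyloxy)-4-methoxybenzoic acid (COc1ccc(C(=O)O)cc1OCc1ccccc1; DCC, DMAP, CH2Cl2) gives 2-acetyl-3,5-bis(benzyloxy)-6-[4-(benzyloxy)benzyl]phenyl 3-(benzyloxy)-4-methoxybenzoate F4. Base-mediated 1,5-acyl shift (KOH, pyridine, 50 °C; AcOH quench) gives 1-{4,6-bis(benzyloxy)-3-[4-(benzyloxy)benzyl]-2-hydroxyphenyl}-3-[3-(benzyloxy)-4-methoxyphenyl]propane-1,3-dione F5. Cyclodehydration (NaOAc, AcOH, 100 °C) gives 10 with no oxidant present.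

**Further compounds**
F1 | step 2 | 3-acetyl-4,6-bis(benzyloxy)-2-hydroxybenzaldehyde | CC(=O)c1c(O)c(C=O)c(OCc2ccccc2)cc1OCc3ccccc3
F2 | step 3 | 1-[4,6-bis(benzyloxy)-2-hydroxy-3-iodophenyl]ethan-1-one | CC(=O)c1c(O)c(I)c(OCc2ccccc2)cc1OCc3ccccc3
F3 | step 3 | [4-(benzyloxy)benzyl]zinc chloride | Cl[Zn]Cc1ccc(OCc2ccccc2)cc1
F4 | step 5 | 2-acetyl-3,5-bis(benzyloxy)-6-[4-(benzyloxy)benzyl]phenyl 3-(benzyloxy)-4-methoxybenzoate | CC(=O)c1c(OC(=O)c2ccc(OC)c(OCc3ccccc3)c2)c(Cc4ccc(OCc5ccccc5)cc4)c(OCc6ccccc6)cc1OCc7ccccc7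
F5 | step 5 | 1-{4,6-bis(benzyloxy)-3-[4-(benzyloxy)benzyl]-2-hydroxyphenyl}-3-[3-(benzyloxy)-4-methoxyphenyl]propane-1,3-dione | COc1ccc(C(=O)CC(=O)c2c(O)c(Cc3ccc(OCc4ccccc4)cc3)c(OCc5ccccc5)cc2OCc6ccccc6)cc1OCc7ccccc7
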